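**Retrosynthetic overview**
1. The target comes from its tetra-O-benzyl ether by neutral global hydrogenolysis as the last step.
2. Key disconnection is C2–C1' rather than the 3'–8'' biaryl bond. A Rh-catalysed enantioselective 1,4-addition of a flavone-bearing arylboronic acid to 5,7-bis(benzyloxy)chromone joins the two halves and sets C2 in one step.
3. The boronic acid comes from the aryl bromide. Its flavone pyranone ring is closed by aldol condensation and I2/DMSO on a preformed biaryl acetophenone.
4. The C3'–C8'' bond is made early by Pb(IV) ligand-coupling ortho C–H arylation of a phenol that has only one free ortho position, so the A-ring needs no halide.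
5. Both halves derive from one acetophenone. Order of construction: chromone ring, biaryl bond, flavone ring, then the flavanone C2 stereocentre.

Assumption: the SMILES encodes (2S). The biaryl axis (three ortho oxygens, one ortho H) is not specified and is treated as configurationally labile.

**Step 1**
Reactants: 1, 2,4,6-trihydroxyacetophenone; 2, benzyl bromide
Product: 3, 1-[2,4-bis(benzyloxy)-6-hydroxyphenyl]ethanone
Conditions: BnBr (2.05 equiv), K2CO3, DMF, 0 °C to rt
Reagents that add atoms: benzyl bromide, BrCc1ccccc1
Why: In this Williamson etherification the 4-OH and one of the two equivalent ortho OH groups are alkylated, and the remaining OH is hydrogen-bonded to the acetyl C=O and stays free with 2 equiv of halide.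

**Step 2**
Reactants: 3; 4, N,N-dimethylformamide dimethyl acetal
Product: 5, 5,7-bis(benzyloxy)-4H-chromen-4-one
Conditions: DMF-DMA (3 equiv), toluene, 100 °C; concentrate; conc. HCl, CH2Cl2, 40 °C
Reagents that add atoms: DMF-DMA, COC(OC)N(C)C (supplies C2–H)
Why: Enaminone formation at the acetyl CH3 followed by acid-promoted phenol addition and loss of Me2NH is the standard synthesis of 2,3-unsubstituted chromones, and aryl benzyl ethers tolerate the brief HCl treatment.

**Step 3**
Reactants: 3; 6, (5-bromo-2-methoxyphenyl)boronic acid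
Product: 7, 1-[4,6-bis(benzyloxy)-5'-bromo-2-hydroxy-2'-methoxybiphenyl-3-yl]ethanone
Conditions: 6 (1.3 equiv), Pb(OAc)4 (1.25 equiv), Hg(OAc)2 (10 mol %), CHCl3, 40 °C to rt; then 3 (1.0 equiv), pyridine (4 equiv), 60 °C
Reagents that add atoms: (5-bromo-2-methoxyphenyl)boronic acid, COc1ccc(Br)cc1B(O)O (transfers its aryl group)
Why: In this Pinhey–Barton ligand-coupling ortho-arylation, B-to-Pb exchange gives ArPb(OAc)3, the phenol binds Pb(IV), and the aryl group is delivered to the only free ortho carbon (C3–H, the future C8'', activated by O and two OBn groups) with C–Br untouched; 3,5-dialkoxyphenols and hindered o-methoxyaryllead reagents are established partners, while the o-acylphenol is a substrate extension.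

**Step 4**
Reactants: 7; 8, 4-methoxybenzaldehyde
Product: 9, (E)-1-[4,6-bis(benzyloxy)-5'-bromo-2-hydroxy-2'-methoxybiphenyl-3-yl]-3-(4-methoxyphenyl)prop-2-en-1-one
Conditions: 8 (1.2 equiv), 50% aq. KOH, EtOH–THF, rt, 48 h
Reagents that add atoms: 4-methoxybenzaldehyde, COc1ccc(C=O)cc1
Why: Claisen–Schmidt aldol condensation with a non-enolisable aldehyde gives the (E)-2'-hydroxychalcone, and any flavanone formed by oxa-Michael closure converges to the same product in step 5.

**Step 5**
Reactants: 9
Product: 10, 5,7-bis(benzyloxy)-8-(5-bromo-2-methoxyphenyl)-2-(4-methoxyphenyl)-4H-chromen-4-one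
Conditions: I2 (10 mol %), DMSO, 130 °C; aq. Na2S2O3 work-up
Reagents that add atoms: none
Why: I2/DMSO oxidative cyclisation (oxa-Michael closure through the only free phenol, α-iodination, HI loss, DMSO as terminal oxidant) places the aryl group unambiguously at C8, and ArBr, OBn and OMe survive.

**Step 6**
Reactants: 10; 11, tetrahydroxydiboron
Product: 12, {3-[5,7-bis(benzyloxy)-2-(4-methoxyphenyl)-4-oxo-4H-chromen-8-yl]-4-methoxyphenyl}boronic acid
Conditions: B2(OH)4 (3 equiv), XPhos Pd G2 (2 mol %), XPhos (4 mol %), KOAc (3 equiv), EtOH–THF, 80 °C; dilute acid work-up, trituration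
Reagents that add atoms: tetrahydroxydiboron, OB(O)B(O)O
Why: Miyaura-type Pd-catalysed borylation of an unhindered C–Br bond (H at both ortho positions) gives the free boronic acid directly, and KOAc is too mild to affect the flavone or the benzyl ethers.

**Step 7 (key step)**
Reactants: 12 (1.0 equiv); 5 (1.5 equiv)
Product: 13, (2S)-5,7-bis(benzyloxy)-2-{3-[5,7-bis(benzyloxy)-2-(4-methoxyphenyl)-4-oxo-4H-chromen-8-yl]-4-methoxyphenyl}-2,3-dihydro-4H-chromen-4-one
Conditions: preformed [Rh(OH)((S)-MeO-F12-BIPHEP)]2 (5 mol % Rh; from [RhCl(C2H4)2]2, ligand, KOH), CH2Cl2, 25–35 °C. Ligand: (S)-2,2'-bis[bis(3,4,5-trifluorophenyl)phosphino]-6,6'-dimethoxybiphenyl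
Reagents that add atoms: none beyond reactants 5 and 12 (H at C3 comes from B–OH/water)
Why: In this Hayashi–Miyaura Rh(I)-catalysed enantioselective 1,4-addition to a chromone, Ar–Rh inserts the unsubstituted C2=C3 of 5 (the β,β-disubstituted flavone C=C in 12 is inert), the (S)-biaryl diphosphine directs the aryl group to the C2 Re face (same sense as (S)-BINAP giving (S)-3-arylcyclohexanone) to set 2S, and base-free, non-aqueous, near-rt conditions suppress retro-oxa-Michael racemisation.

**Step 8**
Reactants: 13
Product: 14, (2S)-2,3-dihydro-4',4'''-di-O-methylamentoflavone (target)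
Conditions: H2 (1 atm), 10% Pd/C, EtOAc–THF, rt, monitored closely; Sephadex LH-20, no base
Reagents that add atoms: none
Why: Neutral hydrogenolysis cleaves the four aryl benzyl ethers faster than it reduces the flavone C=C or the cyclic C2–O bond, leaves the aryl methyl ethers intact, and with no acid or base present does not epimerise C2.

**Compound list**
1 | 2,4,6-trihydroxyacetophenone | CC(=O)c1c(O)cc(O)cc1O | starting material
2 | benzyl bromide | BrCc1ccccc1 | starting material
3 | 1-[2,4-bis(benzyloxy)-6-hydroxyphenyl]ethanone | CC(=O)c1c(O)cc(OCc2ccccc2)cc1OCc1ccccc1 | intermediate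
4 | N,N-dimethylformamide dimethyl acetal | COC(OC)N(C)C | starting material
5 | 5,7-bis(benzyloxy)-4H-chromen-4-one | O=c1ccoc2cc(OCc3ccccc3)cc(OCc3ccccc3)c12 | intermediate
6 | (5-bromo-2-methoxyphenyl)boronic acid | COc1ccc(Br)cc1B(O)O | starting material
7 | 1-[4,6-bis(benzyloxy)-5'-bromo-2-hydroxy-2'-methoxybiphenyl-3-yl]ethanone | CC(=O)c1c(O)c(-c2cc(Br)ccc2OC)c(OCc2ccccc2)cc1OCc1ccccc1 | intermediate
8 | 4-methoxybenzaldehyde | COc1ccc(C=O)cc1 | starting material
9 | (E)-chalcone of 7 and 8 | COc1ccc(/C=C/C(=O)c2c(O)c(-c3cc(Br)ccc3OC)c(OCc3ccccc3)cc2OCc2ccccc2)cc1 | intermediate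
10 | 5,7-bis(benzyloxy)-8-(5-bromo-2-methoxyphenyl)-2-(4-methoxyphenyl)-4H-chromen-4-one | COc1ccc(-c2cc(=O)c3c(OCc4ccccc4)cc(OCc4ccccc4)c(-c4cc(Br)ccc4OC)c3o2)cc1 | intermediate
11 | tetrahydroxydiboron | OB(O)B(O)O | starting material
12 | {3-[5,7-bis(benzyloxy)-2-(4-methoxyphenyl)-4-oxo-4H-chromen-8-yl]-4-methoxyphenyl}boronic acid | COc1ccc(-c2cc(=O)c3c(OCc4ccccc4)cc(OCc4ccccc4)c(-c4cc(B(O)O)ccc4OC)c3o2)cc1 | intermediate
13 | (2S)-5,7,5'',7''-tetra-O-benzyl-2,3-dihydro-4',4'''-di-O-methylamentoflavone | COc1ccc(-c2cc(=O)c3c(OCc4ccccc4)cc(OCc4ccccc4)c(-c4cc([C@@H]5CC(=O)c6c(OCc7ccccc7)cc(OCc7ccccc7)cc6O5)ccc4OC)c3o2)cc1 | intermediate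
14 | (2S)-2,3-dihydro-4',4'''-di-O-methylamentoflavone | COc1ccc(-c2cc(=O)c3c(O)cc(O)c(-c4cc([C@@H]5CC(=O)c6c(O)cc(O)cc6O5)ccc4OC)c3o2)cc1 | target

**Totals**
Total steps: 8. Longest linear sequence: 7 (steps 1, 3, 4, 5, 6, 7, 8). Step 2 is the side branch from the shared intermediate 3.

**Three steps most likely to fail, with fallbacks**
1. **Step 7.**
   - Risks: the electron-rich 5,7-dialkoxychromone may insert slowly. The large boronic acid may protodeboronate. The facial sense is predicted by analogy and must be confirmed by CD, where a (2S)-flavanone shows a positive band near 330 nm and a negative band near 290 nm.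
   - Fallback: abandon the C2–C1' coupling. Formylate bromide 10 with Pd/CO–H2 and condense the aldehyde with the β-ketoester derived from 3 (Knoevenagel). Close the flavanone ring by cinchona–thiourea-catalysed enantioselective oxa-Michael addition, then decarboxylate. Alternatively, cyclise racemically and resolve by Ru-TsDPEN transfer-hydrogenation kinetic resolution.
2. **Step 3.**
   - Risks: the hydrogen-bonded o-acylphenol may exchange poorly onto Pb(IV). O-arylation or Wessely-type oxidation may compete.
   - Fallback: switch to halogenation and cross-coupling at this simple stage. Iodinate 3 at C3 with NIS, then couple with 6 under Pd catalysis, where C–I reacts well before C–Br.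
3. **Step 6.**
   - Risks: the lipophilic substrate may dissolve poorly in the alcohol medium. Hydrodebromination may compete. The free boronic acid may be difficult to isolate.
   - Fallback: change the nucleophile class. Borylate with B2pin2, convert to the crystalline potassium aryltrifluoroborate with KHF2, and use that salt directly in the Rh-catalysed 1,4-addition.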